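Look at the plateaus.

| setting | cedar | elm | flask |
|---|---|---|---|
| substrate | 0.10 M | 0.10 M | 0.10 M |
| partner | 0.060 M | 0.060 M | 0.0600 M |
| second reagent | 0.095 M | 0.095 M | 0.0950 M |
| third reagent | 0.050 M | 0.075 M | 0.100 M |
| remark | run made earlier | run made earlier |  |
| time |  |  | 4.0 d |

| run | time / d | over-reaction product / % | target / % |
|---|---|---|---|
| cedar | 0.417 | 17.1 | 29.8 |
| cedar | 1.04 | 47.2 | 4.3 |
| cedar | 2.08 | 49.4 | 0 |
| cedar | 3.00 | 49.8 | 0 |
| elm | 0.417 | 18.9 | 41.6 |
| elm | 1.04 | 47.4 | 12.6 |
| elm | 2.08 | 59.8 | 0.5 |
| elm | 3.00 | 60.3 | 0.9 |

(scatter of a reading: 1 percentage point)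

1. which holds at 4.0 d: what has brought the reaction to rest, or that it has not come to rest (the second reagent has run out first / it is still moving / the partner has run out first / all of the substrate has reacted / the third reagent has run out first)
2. amount of over-reaction product at 4.0 d, in percent of the substrate charged

Cedar stands at 49.8% of over-reaction product at 3.00 d and elm at 60.3% at 3.00 d, and between 2.08 d and 3.00 d neither has moved by more than the scatter of 1 percentage point. Two people at the board read these plateaus differently.

The line-drawer reasons from third reagent. Raising [third reagent] from 0.050 M to 0.075 M gained 10 points, and the flask adds the same step once more, to 0.100 M, so a straight line through the two plateaus gives 70.8%.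

The counter, and I stand with him, reasons from the one-to-one steps of the chain. He carries the ceiling, the smallest charge as a share of the substrate charge, which is 60.0% for the flask. There [partner] = 0.0600 M is the limiting reagent, lower than second and third reagent. The same reckoning gives 50.0% for cedar and 60.0% for elm, both within the scatter of their plateaus. Elm had flattened by 2.08 d, and the flask gets twice that time.

The forecast takes the counter's side: 60% at 4.0 d, and as what holds then, that the partner has run out first, with the words “so the partner runs out first”.

The flask gives 60.0% at 4.0 d, and what holds then is that the partner has run out first, with 0% of the partner's charge left.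

    substrate + partner → intermediate A (k = 0.437 L mol⁻¹ min⁻¹)
    second reagent + intermediate A → intermediate B (k = 11.2 L mol⁻¹ min⁻¹)
    third reagent + intermediate B → target (k = 0.427 L mol⁻¹ min⁻¹)
    target → over-reaction product (k = 0.00809 min⁻¹)
    crystals ⇌ target, rate k5*(cs5 - [target]) while solid is left; crystals form when [target] > cs5 (solubility = 3.90 mM, k = 2.76 min⁻¹)

So the ceiling of 60.0% stands, and the line's 70.8% does not. The line-drawer's reading belongs to flasks like cedar, where [third reagent] = 0.050 M lies below [partner]. A neighbour charged like the flask but with 0.025 M of third reagent has a ceiling of 25.0%. At 4.00 d that neighbour holds 0% of its charge of third reagent, and of the substrate charged 35.0% stands as intermediate B and 25.0% as over-reaction product.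

All runs were computed for substances that don't exist, noise included.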